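**Retrosynthetic overview**

1. Target 19 ⇐ protected dihydrobenzofuran 17 (two tert-butyl carbonates, three benzyl ethers) by methanolysis and hydrogenolysis.
2. 17 ⇐ one-pot union of aldehyde 6 (carries ring A, the benzene ring C3a–C7a), arylmagnesium 11 (the C3 aryl) and chiral benzylic sulfonium ylide 15 (C2 and its aryl). Grignard addition and Boc shift give ortho-quinone methide 14; a [4+1] annulation then closes ring B (O1, C2, C3, C3a, C7a) by C2–C3 and then O1–C2.
3. Enabling feature: C3a lies between the two oxygen-bearing carbons C4 and C7a, and ring A is symmetric about the C3a···C6 axis. In 6 both oxygens are the same Boc carbonate, so whichever one migrates gives the same quinone methide and the other stays as protecting group. C2 is benzylic to a para-oxygenated ring, which stabilises the ylide carbon and eases the closing SN2.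
4. 6 ⇐ dihydroresveratrol 1 by directed ortho-metalation and formylation between the two ring-A oxygens. All four benzene rings are bought; ring B is the only ring made, in the key step.

Key step: step 6

Assumption: the (1R,4R,5R)-isothiocineole-derived ylide is taken to react on the face anti to its gem-dimethyl carbon with the aryl group syn to the sulfur lone pair, which leads to 2S; if the sense proves opposite, the enantiomeric sulfide from (S)-limonene is used with no other change.

**Step 1**
Reactants: 1 dihydroresveratrol (5-[2-(4-hydroxyphenyl)ethyl]benzene-1,3-diol)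
Product: 2 1,3-bis(methoxymethoxy)-5-{2-[4-(methoxymethoxy)phenyl]ethyl}benzene
Conditions: NaH (3.6 equiv), MOMCl (3.6 equiv), DMF, 0 °C → rt
Reagents that add atoms: chloromethyl methyl ether, COCCl
Why: Williamson O-alkylation of the three phenoxides; the MOM ethers should survive n-BuLi and direct the ortho-lithiation of step 2.

**Step 2**
Reactants: 2 tris-MOM ether
Product: 4 2,6-bis(methoxymethoxy)-4-{2-[4-(methoxymethoxy)phenyl]ethyl}benzaldehyde, via aryllithium 3 (not isolated)
Conditions: n-BuLi (1.2 equiv), THF, 0 °C; then DMF, 0 °C → rt; H2O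
Reagents that add atoms: N,N-dimethylformamide, CN(C)C=O
Why: Directed ortho-metalation; the carbon between the two OMOM groups is doubly activated and should lithiate in preference to the sites next to the single OMOM group, and DMF then formylates it.

**Step 3**
Reactants: 4 tris-MOM aldehyde
Product: 5 2,6-dihydroxy-4-[2-(4-hydroxyphenyl)ethyl]benzaldehyde
Conditions: conc. HCl (cat.), MeOH, 50 °C; aqueous work-up
Reagents that add atoms: none
Why: Acid-catalysed acetal exchange removes the three MOM groups as dimethoxymethane; the hydrogen-bonded aldehyde should be returned intact on aqueous work-up.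

**Step 4**
Reactants: 5 trihydroxy aldehyde
Product: 6 2,6-bis(tert-butoxycarbonyloxy)-4-{2-[4-(tert-butoxycarbonyloxy)phenyl]ethyl}benzaldehyde
Conditions: Boc2O (3.6 equiv), DMAP (0.1 equiv), i-Pr2NEt, THF, 0 °C → rt
Reagents that add atoms: di-tert-butyl dicarbonate, CC(C)(C)OC(=O)OC(=O)OC(C)(C)C
Why: DMAP-catalysed O-acylation should convert all three phenols into tert-butyl carbonates; the two ortho carbonates are equivalent and serve as migrating group and protecting group in step 6.

**Step 5**
Reactants: 7 (1R,4R,5R)-isothiocineole (4,7,7-trimethyl-6-thiabicyclo[3.2.1]octane, the enantiomer derived from (R)-limonene); 8 4-(benzyloxy)benzyl bromide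
Product: 9 (1R,4R,5R,6R)-6-[4-(benzyloxy)benzyl]-4,7,7-trimethyl-6-thiabicyclo[3.2.1]octan-6-ium trifluoromethanesulfonate
Conditions: LiOSO2CF3 (5 equiv), CH2Cl2/H2O, rt
Reagents that add atoms: lithium trifluoromethanesulfonate, [Li+].[O-]S(=O)(=O)C(F)(F)F
Why: S-alkylation of the sulfide with anion metathesis to the triflate; the bicyclic framework exposes only the exo lone pair, so a single sulfonium diastereomer should form.

**Step 6**
Reactants: 6 tris-Boc aldehyde; 10 1,3-bis(benzyloxy)-5-bromobenzene; 9 sulfonium triflate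
Product: 17 tert-butyl (2S,3S)-2-[4-(benzyloxy)phenyl]-3-[3,5-bis(benzyloxy)phenyl]-6-{2-[4-(tert-butoxycarbonyloxy)phenyl]ethyl}-2,3-dihydro-1-benzofuran-4-yl carbonate, via arylmagnesium bromide 11 (not isolated), via magnesium alkoxide 12 (not isolated), via phenoxide benzylic carbonate 13 (not isolated), via ortho-quinone methide 14 (not isolated), via sulfonium ylide 15 (not isolated), via betaine 16 (not isolated)
Conditions: 10, Mg, THF, rt (gives 11, 1.0 equiv); add to 6, THF, −78 °C; then cannulate in 15 [from 9 (1.3 equiv), LiN(SiMe3)2 (1.25 equiv), THF, −78 °C]; −78 → 0 °C; aq. NH4Cl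
Reagents that add atoms: none
Why: Proposed new method: Mechanism: Grignard 11 adds to the aldehyde of 6, alkoxide 12 takes over one of the two equivalent ortho tert-butyl carbonates (O-to-O acyl shift) and phenoxide 13 expels tert-butyl carbonate to give ortho-quinone methide 14, whose exocyclic carbon (C3) is attacked by the benzylic carbon of ylide 15 (C2–C3 bond), after which the phenoxide of betaine 16 displaces the sulfide at C2 and forms the O1–C2 bond. Closest known reaction types are the low-temperature generation of ortho-quinone methides from ortho-(Boc-oxy)benzaldehydes and organomagnesium reagents, the base-mediated formal [4+1] annulation of ortho-quinone methides with sulfur ylides to trans-2,3-dihydrobenzofurans, and the epoxidations with isothiocineole-derived benzylic ylides; untested are their one-pot combination and a chiral semi-stabilised ylide in the [4+1] mode. Ring B should close in a 5-exo-tet SN2 step with inversion at C2. C2 is reagent-controlled (the rigid sulfide gives one sulfonium diastereomer and one ylide conformer, its gem-dimethyl carbon shields one face of the ylide carbon, and inversion then gives 2S), while C3 is set in the same C–C bond formation by the anti-type approach of the two aryl-bearing carbons, the one that closes to the 2,3-trans ring, so 3S should follow from 2S. The step needs chemoselective Grignard addition to CHO beside three aryl carbonates (secured by −78 °C, one equivalent and the bulky tert-butyl groups) and release of 14 only while 15 is still intact (the magnesium phenoxide should eliminate below 0 °C). No regiochemical choice arises in the ring closure because the two oxygens flanking C3a are equivalent in 6, and the unused one stays protected as its carbonate, which also keeps 14 neutral and electrophilic.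

**Step 7**
Reactants: 17 bis-carbonate tris-benzyl ether
Product: 18 (2S,3S)-2-[4-(benzyloxy)phenyl]-3-[3,5-bis(benzyloxy)phenyl]-6-[2-(4-hydroxyphenyl)ethyl]-2,3-dihydro-1-benzofuran-4-ol
Conditions: K2CO3 (0.3 equiv), MeOH/THF, 0 °C → rt
Reagents that add atoms: none
Why: Base-catalysed methanolysis (transesterification) of the two aryl carbonates; the C2 aryl oxygen is still benzylated, so no para-phenoxide can open ring B and both stereocenters should stay untouched.

**Step 8**
Reactants: 18 diphenol tris-benzyl ether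
Product: 19 (2S,3S)-3-(3,5-dihydroxyphenyl)-2-(4-hydroxyphenyl)-6-[2-(4-hydroxyphenyl)ethyl]-2,3-dihydro-1-benzofuran-4-ol (target)
Conditions: H2 (1 atm), 10% Pd/C, EtOAc/MeOH, rt, stopped at full debenzylation
Reagents that add atoms: none
Why: Hydrogenolysis of the three aryl benzyl ethers; the cyclic benzylic C2–O1 ether should react more slowly, as in the debenzylation of flavans, and no stereocenter is involved.

**Compound list**

1 | dihydroresveratrol, 5-[2-(4-hydroxyphenyl)ethyl]benzene-1,3-diol | Oc1ccc(CCc2cc(O)cc(O)c2)cc1 | starting material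
2 | 1,3-bis(methoxymethoxy)-5-{2-[4-(methoxymethoxy)phenyl]ethyl}benzene | COCOc1ccc(CCc2cc(OCOC)cc(OCOC)c2)cc1 | intermediate
3 | 2-lithio derivative of 2 (lithium between the two OMOM groups) | [Li]c1c(OCOC)cc(CCc2ccc(OCOC)cc2)cc1OCOC | intermediate (not isolated)
4 | 2,6-bis(methoxymethoxy)-4-{2-[4-(methoxymethoxy)phenyl]ethyl}benzaldehyde | O=Cc1c(OCOC)cc(CCc2ccc(OCOC)cc2)cc1OCOC | intermediate
5 | 2,6-dihydroxy-4-[2-(4-hydroxyphenyl)ethyl]benzaldehyde | O=Cc1c(O)cc(CCc2ccc(O)cc2)cc1O | intermediate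
6 | 2,6-bis(tert-butoxycarbonyloxy)-4-{2-[4-(tert-butoxycarbonyloxy)phenyl]ethyl}benzaldehyde | O=Cc1c(OC(=O)OC(C)(C)C)cc(CCc2ccc(OC(=O)OC(C)(C)C)cc2)cc1OC(=O)OC(C)(C)C | intermediate
7 | (1R,4R,5R)-isothiocineole, (1R,4R,5R)-4,7,7-trimethyl-6-thiabicyclo[3.2.1]octane | C[C@@H]1CC[C@@H]2C[C@H]1SC2(C)C | starting material
8 | 4-(benzyloxy)benzyl bromide | BrCc1ccc(OCc2ccccc2)cc1 | starting material
9 | (1R,4R,5R,6R)-6-[4-(benzyloxy)benzyl]-4,7,7-trimethyl-6-thiabicyclo[3.2.1]octan-6-ium trifluoromethanesulfonate (benzyl group exo on sulfur) | C[C@@H]1CC[C@@H]2C[C@H]1[S@@+](Cc1ccc(OCc3ccccc3)cc1)C2(C)C.[O-]S(=O)(=O)C(F)(F)F | intermediate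
10 | 1,3-bis(benzyloxy)-5-bromobenzene | Brc1cc(OCc2ccccc2)cc(OCc2ccccc2)c1 | starting material
11 | 3,5-bis(benzyloxy)phenylmagnesium bromide | Br[Mg]c1cc(OCc2ccccc2)cc(OCc2ccccc2)c1 | intermediate (not isolated)
12 | bromomagnesium alkoxide from addition of 11 to the aldehyde of 6 (racemic carbinol carbon) | Br[Mg]OC(c1cc(OCc2ccccc2)cc(OCc2ccccc2)c1)c1c(OC(=O)OC(C)(C)C)cc(CCc2ccc(OC(=O)OC(C)(C)C)cc2)cc1OC(=O)OC(C)(C)C | intermediate (not isolated)
13 | bromomagnesium phenoxide with the Boc group shifted to the benzylic oxygen | Br[Mg]Oc1cc(CCc2ccc(OC(=O)OC(C)(C)C)cc2)cc(OC(=O)OC(C)(C)C)c1C(OC(=O)OC(C)(C)C)c1cc(OCc2ccccc2)cc(OCc2ccccc2)c1 | intermediate (not isolated)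
14 | ortho-quinone methide: 6-[3,5-bis(benzyloxy)benzylidene]-5-(tert-butoxycarbonyloxy)-3-{2-[4-(tert-butoxycarbonyloxy)phenyl]ethyl}cyclohexa-2,4-dien-1-one | O=C1C=C(CCc2ccc(OC(=O)OC(C)(C)C)cc2)C=C(OC(=O)OC(C)(C)C)C1=Cc1cc(OCc2ccccc2)cc(OCc2ccccc2)c1 | intermediate (not isolated)
15 | sulfonium ylide of 9 (benzylic carbon deprotonated) | C[C@@H]1CC[C@@H]2C[C@H]1[S@@+]([CH-]c1ccc(OCc3ccccc3)cc1)C2(C)C | intermediate (not isolated)
16 | betaine: 3-(tert-butoxycarbonyloxy)-5-{2-[4-(tert-butoxycarbonyloxy)phenyl]ethyl}-2-{(1S,2R)-1-[3,5-bis(benzyloxy)phenyl]-2-[4-(benzyloxy)phenyl]-2-(isothiocineol-6-ium-6-yl)ethyl}phenolate | [O-]c1cc(CCc2ccc(OC(=O)OC(C)(C)C)cc2)cc(OC(=O)OC(C)(C)C)c1[C@H](c1cc(OCc2ccccc2)cc(OCc2ccccc2)c1)[C@H](c1ccc(OCc2ccccc2)cc1)[S@@+]1[C@@H]2C[C@@H](CC[C@H]2C)C1(C)C | intermediate (not isolated)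
17 | tert-butyl (2S,3S)-2-[4-(benzyloxy)phenyl]-3-[3,5-bis(benzyloxy)phenyl]-6-{2-[4-(tert-butoxycarbonyloxy)phenyl]ethyl}-2,3-dihydro-1-benzofuran-4-yl carbonate | CC(C)(C)OC(=O)Oc1ccc(CCc2cc(OC(=O)OC(C)(C)C)c3c(c2)O[C@H](c2ccc(OCc4ccccc4)cc2)[C@H]3c2cc(OCc4ccccc4)cc(OCc4ccccc4)c2)cc1 | intermediate
18 | (2S,3S)-2-[4-(benzyloxy)phenyl]-3-[3,5-bis(benzyloxy)phenyl]-6-[2-(4-hydroxyphenyl)ethyl]-2,3-dihydro-1-benzofuran-4-ol | Oc1ccc(CCc2cc(O)c3c(c2)O[C@H](c2ccc(OCc4ccccc4)cc2)[C@H]3c2cc(OCc4ccccc4)cc(OCc4ccccc4)c2)cc1 | intermediate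
19 | (2S,3S)-3-(3,5-dihydroxyphenyl)-2-(4-hydroxyphenyl)-6-[2-(4-hydroxyphenyl)ethyl]-2,3-dihydro-1-benzofuran-4-ol (CNP0315602.1) | Oc1ccc(CCc2cc(O)c3c(c2)O[C@H](c2ccc(O)cc2)[C@H]3c2cc(O)cc(O)c2)cc1 | target

**Step count and risks**

Total step count: 8. Longest linear sequence: 7 steps (steps 1, 2, 3, 4, 6, 7, 8).

Steps most likely to fail:

Step 6 (proposed new method). The ylide may be lost, by thermal decay or C-acylation by an aryl carbonate, before the quinone methide is released. The quinone methide may oligomerise, the betaine may lose sulfide by E2 elimination, or the facial and relative selectivity may be poor. The fallback uses known chemistry only, sets out from 5 and comes back to the route at 19. Selective O-benzylation of 5 (BnBr 2.1 equiv, K2CO3, acetone; the last, chelated ortho hydroxyl stays free) should give 2-(benzyloxy)-4-{2-[4-(benzyloxy)phenyl]ethyl}-6-hydroxybenzaldehyde F1. Addition of Grignard 11 (2.2 equiv, THF, 0 °C) should give 3-(benzyloxy)-2-{[3,5-bis(benzyloxy)phenyl](hydroxy)methyl}-5-{2-[4-(benzyloxy)phenyl]ethyl}phenol F2. p-Toluenesulfinic acid (CH2Cl2, rt) should convert it into the storable quinone methide precursor 3-(benzyloxy)-2-{[3,5-bis(benzyloxy)phenyl](4-methylbenzenesulfonyl)methyl}-5-{2-[4-(benzyloxy)phenyl]ethyl}phenol F3. Treating F3 with [4-(benzyloxy)benzyl]dimethylsulfonium bromide F4 (from 8 and dimethyl sulfide) and Cs2CO3 in CH2Cl2 at rt is the established base-mediated sulfur-ylide [4+1] annulation and should give the racemic trans-2-[4-(benzyloxy)phenyl]-4-(benzyloxy)-3-[3,5-bis(benzyloxy)phenyl]-6-{2-[4-(benzyloxy)phenyl]ethyl}-2,3-dihydro-1-benzofuran F5. Preparative HPLC on a chiral stationary phase should give its (2S,3S)-enantiomer F6, and hydrogenolysis of F6 (H2, Pd/C) should give 19.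

Step 8. Hydrogenolytic opening of the benzylic C2–O1 bond of ring B may compete with debenzylation (over-reduction to a ring-opened triarylethane). The fallback sets out from 18 and comes back at 19: non-reductive Lewis-acid dealkylation with BCl3 and pentamethylbenzene as benzyl-cation scavenger (CH2Cl2, −78 °C). Any reversible ionisation at C2 should re-close to the trans ring because C3 is untouched. No new compound is made.

Step 5. Solvolysis of the electron-rich benzylic bromide in the two-phase medium and reversible loss of sulfide from the product salt may prevent clean salt formation. The fallback sets out from 7 and comes back at 15: 4-(benzyloxy)benzyl alcohol F7 is ionised with HBF4·OEt2 in dry CH2Cl2 at 0 °C in the presence of 7, so that the sulfide traps the benzylic cation. This should give (1R,4R,5R,6R)-6-[4-(benzyloxy)benzyl]-4,7,7-trimethyl-6-thiabicyclo[3.2.1]octan-6-ium tetrafluoroborate F8, which is deprotonated with LiN(SiMe3)2 to the same ylide 15 in step 6.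

**Further compounds**

F1 | step 6 | 2-(benzyloxy)-4-{2-[4-(benzyloxy)phenyl]ethyl}-6-hydroxybenzaldehyde | O=Cc1c(O)cc(CCc2ccc(OCc3ccccc3)cc2)cc1OCc1ccccc1
F2 | step 6 | 3-(benzyloxy)-2-{[3,5-bis(benzyloxy)phenyl](hydroxy)methyl}-5-{2-[4-(benzyloxy)phenyl]ethyl}phenol (racemic) | OC(c1cc(OCc2ccccc2)cc(OCc2ccccc2)c1)c1c(O)cc(CCc2ccc(OCc3ccccc3)cc2)cc1OCc1ccccc1
F3 | step 6 | 3-(benzyloxy)-2-{[3,5-bis(benzyloxy)phenyl](4-methylbenzenesulfonyl)methyl}-5-{2-[4-(benzyloxy)phenyl]ethyl}phenol (racemic) | Cc1ccc(S(=O)(=O)C(c2cc(OCc3ccccc3)cc(OCc3ccccc3)c2)c2c(O)cc(CCc3ccc(OCc4ccccc4)cc3)cc2OCc2ccccc2)cc1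
F4 | step 6 | [4-(benzyloxy)benzyl]dimethylsulfonium bromide | C[S+](C)Cc1ccc(OCc2ccccc2)cc1.[Br-]
F5 | step 6 | racemic trans-4-(benzyloxy)-2-[4-(benzyloxy)phenyl]-3-[3,5-bis(benzyloxy)phenyl]-6-{2-[4-(benzyloxy)phenyl]ethyl}-2,3-dihydro-1-benzofuran (both enantiomers) | c1ccccc1COc1ccc(CCc2cc(OCc4ccccc4)c3c(c2)O[C@H](c2ccc(OCc4ccccc4)cc2)[C@H]3c2cc(OCc4ccccc4)cc(OCc4ccccc4)c2)cc1.c1ccccc1COc1ccc(CCc2cc(OCc4ccccc4)c3c(c2)O[C@@H](c2ccc(OCc4ccccc4)cc2)[C@@H]3c2cc(OCc4ccccc4)cc(OCc4ccccc4)c2)cc1
F6 | step 6 | (2S,3S)-4-(benzyloxy)-2-[4-(benzyloxy)phenyl]-3-[3,5-bis(benzyloxy)phenyl]-6-{2-[4-(benzyloxy)phenyl]ethyl}-2,3-dihydro-1-benzofuran | c1ccccc1COc1ccc(CCc2cc(OCc4ccccc4)c3c(c2)O[C@H](c2ccc(OCc4ccccc4)cc2)[C@H]3c2cc(OCc4ccccc4)cc(OCc4ccccc4)c2)cc1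
F0 | step 8 | none | none
F7 | step 5 | 4-(benzyloxy)benzyl alcohol | OCc1ccc(OCc2ccccc2)cc1
F8 | step 5 | (1R,4R,5R,6R)-6-[4-(benzyloxy)benzyl]-4,7,7-trimethyl-6-thiabicyclo[3.2.1]octan-6-ium tetrafluoroborate | C[C@@H]1CC[C@@H]2C[C@H]1[S@@+](Cc1ccc(OCc3ccccc3)cc1)C2(C)C.F[B-](F)(F)F
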